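(All runs come from a simulation on assumed constants; noise was put on by code.)

I began with what was left over: once X had gone, the L and G that X had not taken told how X had divided.

| setting | east | north-west | noon | dusk |
|---|---|---|---|---|
| X | 0.82 M | 0.82 M | 0.82 M | 0.82 M |
| L | 0.90 equiv | 3.6 equiv | 1.80 equiv | 1.80 equiv |
| G | 1.2 equiv | 1.2 equiv | 1.20 equiv | 1.20 equiv |
| remark | run made earlier | run made earlier |  |  |
| time |  |  | 3.0 min | 2.0 min |

| run | time / min | E / % | X / % | Z / % | J / % |
|---|---|---|---|---|---|
| east | 0.167 | 32.5 | 24.4 | 40.6 | 1.3 |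
| east | 0.333 | 40.9 | 8.8 | 48.3 | 2.6 |
| east | 0.667 | 44.4 | 0.9 | 50.3 | 3.9 |
| east | 1.00 | 45.1 | 0 | 49.1 | 5.9 |
| east | 1.33 | 44.4 | 0.2 | 48.2 | 6.8 |
| east | 2.00 | 45.3 | 0 | 44.7 | 10.4 |
| east | 2.50 | 45.2 | 0.2 | 42.0 | 12.6 |
| north-west | 0.200 | 15.3 | 0.5 | 81.9 | 1.5 |
| north-west | 0.333 | 15.0 | 0 | 82.0 | 2.5 |
| north-west | 0.417 | 15.1 | 0 | 82.0 | 3.4 |
| north-west | 0.667 | 15.0 | 0 | 79.3 | 5.6 |
| north-west | 1.00 | 15.0 | 0 | 77.4 | 7.5 |
| north-west | 1.50 | 15.2 | 0.1 | 73.6 | 11.0 |
| north-west | 2.50 | 15.8 | 0.4 | 67.4 | 17.3 |

(each reading ± 0.3 percentage points)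

- a reading or a percentage of Z counts all its forms, free or not

1. which of these there is most of at the end, counted by the X in it, noon (J / E / Z / X)
2. which of these there is most of at the end, counted by the X in it, dusk (J / E / Z / X)
3. final amount of the leader among these, as a percentage of the X charged, in noon
4. final amount of the leader among these, as a percentage of the X charged, in dusk

In the east run X read 0% at 2.00 min. I took each Z as having used one L, and counted J with Z because J grows as Z falls. I took each E as having used one G. So 38.8% of the L charge was left, and 62.3% of the G charge had not been taken by X.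

If X meets L and G at rates proportional to each, these two shares are tied together. I defined the selectivity factor S, the logarithm of the share of L left over the logarithm of the share of G not taken by X:

S = 2.00 (east), 2.01 (north-west, at 1.00 min)

My bench rule was to split X as S times the L charge against the G charge. For noon and dusk, with equal charges, this gave a share p into Z and J of 75.0%. But the rule holds the charges still, and that p uses 41.7% of the L charge. So I went round, taking the share of G not taken by X as the S-th root of the share of L left, with E as the rest of X: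

p: 75.0% → 71.6% → 73.1% → 72.5%

The forecast put Z and J at about 72.6 and said “the X split is fixed early and Z then slowly decays to J”. It gave Z at 53.9% (51.5% to 56%) for noon and Z at 59.6% (57.5% to 61.5%) for dusk.

The flasks gave Z at 54.7% in noon and Z at 60.1% in dusk.

    X + L → Z (k = 0.152 M⁻¹ s⁻¹)
    X + G → E (k = 0.0769 M⁻¹ s⁻¹)
    Q ⇌ Z, rate k3*(cs3 - [Z]) while solid is left; crystals form when [Z] > cs3 (solubility = 26.0 mM, k = 9.56 s⁻¹)
    G + Z → J (k = 0.0452 M⁻¹ s⁻¹)

In dusk, Z and J came to 72.6% and E to 27.4%, beside my 72.5% and 27.5%. Dissolved Z had a half-life of 0.29 min against loss to J at 0.0420 min, shorter than the 2.0 min of dusk. Yet at 2.00 min dusk still held 60.1% of Z, of which crystals Q held 56.9%, and dissolved Z was made 1.00 times as fast as it was used up.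

A neighbour of dusk had 0.450 equiv of L. There the root swung, so I turned the rule round, taking the share of L left as the share of G not taken by X to the power S:

p: 42.8% → 32.6% → 36.3% → 35.1%

That neighbour gave Z and J of 35.5% and E of 64.3% at 2.00 min.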